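**Strategy.** Ring C of the upper unit is cut at C4–C4a, not at the interflavan bond. Upper C4 is a doubly benzylic methine held between two phloroglucinol rings (ring A through C4a, ring D through lower C6); a C4 cation stabilised by ring D can therefore be trapped by either equivalent ortho carbon of a symmetric ring A aryl ether. This one intramolecular Friedel–Crafts step forms C4–C4a, closes ring C, sets C4 trans to the C3 oxygen and completes the 4→6 biflavan. Its precursor is an open-chain carbinol: benzylated 8-bromo-epicatechin gallate bearing at C6 a CH(OH)–CH(OBn)–CH(OAr)Ar chain, made from a C6 arylmagnesium and a chiral aldehyde.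

Key step: step 14

Remark on notation: rings are lettered A (benzo), B (aryl) and C (pyran) in the upper unit and D (benzo), E (catechol) and F (pyran) in the lower unit; atom numbers are flavan numbers of the unit named, and doubly primed numbers belong to the galloyl ring.

Assumption: the (R)-phosphoric acid of step 7 is taken to deliver the allyl unit to the Re face of the aldehyde, as in allyl- and crotylborations with pinacol boronates, which corresponds to the (1S) carbinol; should the first run show the opposite sense, the (S)-acid is used.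

**Lower fragment**

Step 1
Reactants: 1 (−)-epicatechin 3-O-gallate
Product: 2 4''-O-benzyl-(−)-epicatechin 3-O-gallate (one benzyl ether, on the galloyl oxygen para to the ester carbonyl; 2R,3R)
Conditions: BnBr (1.0 equiv), KHCO3 (1.2 equiv), DMF, Ar, rt; aqueous work-up, short SiO2 plug
Reagents that add atoms: benzyl bromide, BrCc1ccccc1
Why: Williamson etherification under hydrogencarbonate should take the galloyl 4''-OH first, because this phenol, para to the ester carbonyl, is the most acidic of the seven (the selectivity known from the 4-O-benzylation of alkyl gallates), which caps the autoxidation-prone pyrogallol before carbonate is used; no stereocentre is touched, and isomeric or doubly benzylated by-products need not be removed because step 2 converts them into the same ether 3.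

Step 2
Reactants: 2 4''-O-benzyl-epicatechin gallate
Product: 3 5,7,3',4'-tetra-O-benzyl-(−)-epicatechin 3-O-(3,4,5-tri-O-benzylgallate) (hepta-O-benzyl, 2R,3R)
Conditions: BnBr (7 equiv), K2CO3 (9 equiv), DMF, Ar, 0 °C → rt
Reagents that add atoms: benzyl bromide, BrCc1ccccc1
Why: Williamson etherification of the six remaining phenols with a carbonate base in anhydrous DMF should leave the hindered secondary gallate ester and the two existing stereocentres untouched (no new stereocentre), while low temperature and exclusion of air limit C-benzylation of ring D and base-induced C2 epimerisation.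

Step 3
Reactants: 3 hepta-O-benzyl-epicatechin gallate
Product: 4 8-bromo-hepta-O-benzyl-epicatechin gallate
Conditions: NBS (1.0 equiv), CH2Cl2, −78 °C → rt
Reagents that add atoms: N-bromosuccinimide, O=C1CCC(=O)N1Br
Why: Electrophilic aromatic bromination goes to the phloroglucinol-type ring D, whose C8 is the most nucleophilic position of 5,7-di-O-benzylated flavan-3-ols, and the catechol and galloyl rings are far less reactive toward one equivalent of NBS at low temperature.

Step 4
Reactants: 4 8-bromo-hepta-O-benzyl-epicatechin gallate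
Product: 5 8-bromo-6-iodo-hepta-O-benzyl-epicatechin gallate
Conditions: NIS (1.1 equiv), TFA (5 mol%), CH2Cl2/MeCN, 0 °C, dark
Reagents that add atoms: N-iodosuccinimide, O=C1CCC(=O)N1I
Why: Electrophilic aromatic iodination can only occur at C6 on ring D, which remains much more activated (three oxygen donors) than the dialkoxy ring E, so the halogen pattern (bromine at C8 as a blocking group, iodine at C6 as the future interflavan carbon) is fixed on the monomer.

**Upper fragment**

Step 5
Reactants: 6 benzyl propargyl ether
Product: 7 (E)-2-(3-benzyloxyprop-1-enyl)-4,4,5,5-tetramethyl-1,3,2-dioxaborolane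
Conditions: HBpin (1.1 equiv), Cp2Zr(H)Cl (5 mol%), Et3N (10 mol%), neat, 60 °C
Reagents that add atoms: pinacolborane, CC1(C)OBOC1(C)C
Why: Zirconium-hydride-catalysed hydroboration of the terminal alkyne is a syn, anti-Markovnikov addition that places boron on the terminal carbon and gives the (E)-alkenylboronate without touching the benzyl ether.

Step 6
Reactants: 7 (E)-3-benzyloxyprop-1-enyl pinacol boronate
Product: 8 (E)-2-(3-benzyloxyprop-2-enyl)-4,4,5,5-tetramethyl-1,3,2-dioxaborolane ((E)-γ-benzyloxyallyl pinacol boronate)
Conditions: [Ir(cod)(PPh2Me)2]PF6 (3 mol%, activated with H2), THF, rt; used without chromatography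
Reagents that add atoms: none
Why: Iridium-hydride-catalysed alkene transposition (the same 1,3-hydrogen shift that turns allyl ethers into propenyl ethers) moves the double bond toward oxygen to give the allylboronate, and the cationic iridium phosphine catalyst is the one that delivers the (E)-enol ether geometry needed for anti selectivity.

Step 7
Reactants: 8 (E)-γ-benzyloxyallyl pinacol boronate; 9 4-benzyloxybenzaldehyde
Product: 11 (1S,2R)-2-benzyloxy-1-(4-benzyloxyphenyl)but-3-en-1-ol (anti), via pinacol borate ester 10 (not isolated)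
Conditions: (R)-TRIP [(R)-3,3'-bis(2,4,6-triisopropylphenyl)-1,1'-binaphthyl-2,2'-diyl hydrogen phosphate] (5 mol%), 4 Å MS, toluene, −30 °C; then aq NaHCO3
Reagents that add atoms: none
Why: Chiral-phosphoric-acid-catalysed alkoxyallylboration proceeds through a closed chair (Zimmerman–Traxler-type) transition state in which the (E)-γ-benzyloxy group is equatorial, which sets C1–OH and C2–OBn anti, while the phosphate, hydrogen-bonded to a boronate oxygen and to the formyl hydrogen, selects the aldehyde face and so the absolute configuration (1S,2R).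

Step 8
Reactants: 12 phloroglucinol
Product: 13 phloroglucinol triacetate (1,3,5-triacetoxybenzene)
Conditions: Ac2O, pyridine, rt
Reagents that add atoms: acetic anhydride, CC(=O)OC(C)=O
Why: Exhaustive O-acetylation masks the phloroglucinol, whose free trianion would be C-benzylated, as a crystalline triester that releases its phenoxides one at a time in the next step.

Step 9
Reactants: 13 phloroglucinol triacetate
Product: 14 1,3,5-tris(benzyloxy)benzene
Conditions: BnCl (3.6 equiv), NaH (7 equiv), DMF, 0 °C; H2O (3 equiv) added slowly, → rt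
Reagents that add atoms: benzyl chloride, ClCc1ccccc1
Why: Hydroxide generated slowly from NaH and water cleaves each aryl acetate and the phenoxide is O-benzylated as it forms (Williamson etherification), so that the ambident phloroglucinol polyanion never builds up and C-alkylation is suppressed.

Step 10
Reactants: 14 1,3,5-tris(benzyloxy)benzene
Product: 15 3,5-bis(benzyloxy)phenol
Conditions: NaSEt (1.3 equiv), DMF, 130 °C; then 1 M HCl
Reagents that add atoms: none
Why: SN2 dealkylation of a benzyl ether by ethanethiolate stops after one cleavage because the phenoxide formed makes the remaining ether oxygens much poorer leaving groups.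

Step 11
Reactants: 11 anti alcohol; 15 3,5-bis(benzyloxy)phenol
Product: 16 1-{[(1R,2R)-2-benzyloxy-1-(4-benzyloxyphenyl)but-3-en-1-yl]oxy}-3,5-bis(benzyloxy)benzene (syn aryl ether)
Conditions: n-Bu3P (1.5 equiv), TMAD (N,N,N',N'-tetramethylazodicarboxamide, 1.5 equiv), toluene, 0 °C → rt
Reagents that add atoms: none
Why: Mitsunobu etherification displaces the oxyphosphonium of the benzylic alcohol by the phenoxide with inversion (SN2), which turns the anti alcohol into the syn aryl ether and thereby sets the future C2 with its 2,3-cis relationship, the β-benzyloxy group and the non-polar solvent disfavouring ionisation of the benzylic carbon.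

Step 12
Reactants: 16 syn aryl ether
Product: 18 (2S,3R)-2-benzyloxy-3-(4-benzyloxyphenyl)-3-[3,5-bis(benzyloxy)phenoxy]propanal, via vicinal diol 17 (not isolated)
Conditions: OsO4 (2 mol%), NaIO4 (4 equiv), 2,6-lutidine (2 equiv), dioxane/H2O 3:1, rt; crude aldehyde dried azeotropically and used at once
Reagents that add atoms: osmium tetroxide, O=[Os](=O)(=O)=O; sodium periodate (oxygen source that regenerates OsO4), [Na+].[O-][I](=O)(=O)=O
Why: Lemieux–Johnson oxidation (catalytic dihydroxylation followed by periodate cleavage of the diol) removes the terminal methylene without ozone, which would attack the electron-rich ring A, and the lutidine-buffered medium should keep the α-benzyloxy aldehyde from epimerising or losing the β-aryloxy group.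

**Union, key step and deprotection**

Step 13
Reactants: 5 8-bromo-6-iodo-hepta-O-benzyl-epicatechin gallate; 18 aldehyde
Product: 20 seco-dimer carbinol: 8-bromo-hepta-O-benzyl-epicatechin gallate carrying at C6 a (1RS,2R,3R)-2-benzyloxy-3-(4-benzyloxyphenyl)-3-[3,5-bis(benzyloxy)phenoxy]-1-hydroxypropyl group (both C4 epimers), via C6 arylmagnesium chloride 19 (not isolated)
Conditions: 5 (1.3 equiv), iPrMgCl·LiCl (1.25 equiv), THF, −30 °C; then 18 (1.0 equiv), −40 → −20 °C; sat. aq NH4Cl; filtration through Et3N-deactivated SiO2
Reagents that add atoms: none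
Why: Iodine–magnesium exchange is much faster at the C6 iodide than at the C8 bromide and is tolerated at low temperature by the hindered gallate ester, and the 2,6-dialkoxyarylmagnesium then adds to the aldehyde (Grignard addition) to form the C4–C6 bond, the new carbinol centre being left uncontrolled because it is ionised in the next step.

Step 14
Reactants: 20 seco-dimer carbinol (epimer mixture)
Product: 21 8-bromo-undeca-O-benzyl-epiafzelechin-(4β→6)-epicatechin 3-O-gallate (upper unit 3,5,7,4'-tetra-O-benzyl, 2,3-cis-3,4-trans; lower unit 5,7,3',4'-tetra-O-benzyl-8-bromo with 3-O-(3,4,5-tri-O-benzylgalloyl))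
Conditions: BF3·OEt2 (20 mol%), 4 Å MS, CH2Cl2 (0.002 M, slow addition of 20), −78 → −40 °C; Et3N quench
Reagents that add atoms: none
Why: Proposed new method: the Lewis acid ionises the C4 hydroxyl of either epimer of 20, because the cation is a 2,4,6-trioxygenated benzylic (O-benzylated quinone-methide-like) cation delocalised into ring D, and the tethered 3,5-dibenzyloxyphenyl ether attacks it through one of its two equivalent ortho carbons in an intramolecular Friedel–Crafts alkylation; the closest known reaction type is the acid-promoted cyclodehydration of 1-aryl-3-aryloxypropan-1-ols to 4-arylchromans, together with Lewis acid ionisation of C4–O groups in benzylated flavan-3-ols. Ring C is closed in a 6-exo-trig mode with respect to the C4=C6 bond of the cation; the ring A para carbon cannot reach C4, and closure through ring B would need a five-membered ring at a carbon meta to its oxygen. The one new stereocentre, upper C4, is controlled by C3: allylic 1,3-strain with the two ortho benzyloxy groups of ring D holds C3–H in the plane of the cation, so C2 (which carries ring A through O1) and the C3 benzyloxy group lie on opposite faces, the C4–C4a bond forms anti to the C3 oxygen, and the 3,4-trans (4β) isomer results, which should also be the more stable one because ring D sits pseudoaxial, away from the C5 benzyloxy group. The step needs chemoselective ionisation, regioselective arylation and facial selectivity: the first rests on the unique stabilisation of the C4 cation (the C2–O1 ether, the benzyl ethers and the gallate are far harder to ionise), the second on the symmetry of ring A and the six-membered tether, the third on the C3 stereocentre. The in-plane C3–H is poorly aligned for a 1,2-hydride shift or proton loss, and high dilution suppresses intermolecular arylation by the free C6 and C8 positions of ring A.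

Step 15
Reactants: 21 protected 8-bromo dimer
Product: 22 epiafzelechin-(4β→6)-epicatechin 3-O-gallate (CNP0210310.1; upper 2R,3R,4S, lower 2R,3R)
Conditions: H2 (1 atm), Pd(OH)2/C, Et3N (5 equiv), THF/MeOH/H2O, rt
Reagents that add atoms: none
Why: Catalytic hydrogenolysis cleaves the eleven benzyl ethers and, by hydrodehalogenation, the C8–Br bond in one operation, triethylamine neutralising the HBr that would otherwise cleave the acid-labile interflavan bond, while the gallate ester and all five stereocentres are untouched.

**Compound list**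

1 | (−)-epicatechin 3-O-gallate | O=C(O[C@@H]1Cc2c(cc(O)cc2O)O[C@@H]1c1ccc(O)c(O)c1)c1cc(O)c(O)c(O)c1 | starting material
2 | 4''-O-benzyl-(−)-epicatechin 3-O-gallate | O=C(O[C@@H]1Cc2c(cc(O)cc2O)O[C@@H]1c1ccc(O)c(O)c1)c1cc(O)c(OCc5ccccc5)c(O)c1 | intermediate
3 | hepta-O-benzyl-(−)-epicatechin 3-O-gallate | O=C(O[C@@H]1Cc2c(cc(OCc5ccccc5)cc2OCc5ccccc5)O[C@@H]1c1ccc(OCc5ccccc5)c(OCc5ccccc5)c1)c1cc(OCc5ccccc5)c(OCc5ccccc5)c(OCc5ccccc5)c1 | intermediate
4 | 8-bromo-hepta-O-benzyl-epicatechin gallate | O=C(O[C@@H]1Cc2c(c(Br)c(OCc5ccccc5)cc2OCc5ccccc5)O[C@@H]1c1ccc(OCc5ccccc5)c(OCc5ccccc5)c1)c1cc(OCc5ccccc5)c(OCc5ccccc5)c(OCc5ccccc5)c1 | intermediate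
5 | 8-bromo-6-iodo-hepta-O-benzyl-epicatechin gallate | O=C(O[C@@H]1Cc2c(c(Br)c(OCc5ccccc5)c(I)c2OCc5ccccc5)O[C@@H]1c1ccc(OCc5ccccc5)c(OCc5ccccc5)c1)c1cc(OCc5ccccc5)c(OCc5ccccc5)c(OCc5ccccc5)c1 | intermediate
6 | benzyl propargyl ether | C#CCOCc1ccccc1 | starting material
7 | (E)-3-benzyloxyprop-1-enyl pinacol boronate | CC1(C)OB(/C=C/COCc2ccccc2)OC1(C)C | intermediate
8 | (E)-γ-benzyloxyallyl pinacol boronate | CC1(C)OB(C/C=C/OCc2ccccc2)OC1(C)C | intermediate
9 | 4-benzyloxybenzaldehyde | O=Cc1ccc(OCc2ccccc2)cc1 | starting material
10 | pinacol borate ester of alcohol 11 | C=C[C@@H](OCc1ccccc1)[C@@H](OB1OC(C)(C)C(C)(C)O1)c1ccc(OCc2ccccc2)cc1 | intermediate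
11 | (1S,2R)-2-benzyloxy-1-(4-benzyloxyphenyl)but-3-en-1-ol (anti) | C=C[C@@H](OCc1ccccc1)[C@@H](O)c1ccc(OCc2ccccc2)cc1 | intermediate
12 | phloroglucinol | Oc1cc(O)cc(O)c1 | starting material
13 | phloroglucinol triacetate | CC(=O)Oc1cc(OC(C)=O)cc(OC(C)=O)c1 | intermediate
14 | 1,3,5-tris(benzyloxy)benzene | c1ccc(COc2cc(OCc3ccccc3)cc(OCc3ccccc3)c2)cc1 | intermediate
15 | 3,5-bis(benzyloxy)phenol | Oc1cc(OCc2ccccc2)cc(OCc2ccccc2)c1 | intermediate
16 | (1R,2R) syn aryl ether | C=C[C@@H](OCc1ccccc1)[C@H](Oc1cc(OCc2ccccc2)cc(OCc2ccccc2)c1)c1ccc(OCc2ccccc2)cc1 | intermediate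
17 | vicinal diol from 16 (new carbinol centre undefined) | OCC(O)[C@@H](OCc1ccccc1)[C@H](Oc1cc(OCc2ccccc2)cc(OCc2ccccc2)c1)c1ccc(OCc2ccccc2)cc1 | intermediate
18 | (2S,3R)-2-benzyloxy-3-(4-benzyloxyphenyl)-3-[3,5-bis(benzyloxy)phenoxy]propanal | O=C[C@@H](OCc1ccccc1)[C@H](Oc1cc(OCc2ccccc2)cc(OCc2ccccc2)c1)c1ccc(OCc2ccccc2)cc1 | intermediate
19 | C6 arylmagnesium chloride of the lower unit (LiCl complex) | O=C(O[C@@H]1Cc2c(c(Br)c(OCc5ccccc5)c([Mg]Cl)c2OCc5ccccc5)O[C@@H]1c1ccc(OCc5ccccc5)c(OCc5ccccc5)c1)c1cc(OCc5ccccc5)c(OCc5ccccc5)c(OCc5ccccc5)c1 | intermediate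
20 | seco-dimer C4 carbinol (C4 epimers) | O=C(O[C@@H]1Cc2c(c(Br)c(OCc5ccccc5)c(C(O)[C@@H](OCc5ccccc5)[C@H](Oc3cc(OCc5ccccc5)cc(OCc5ccccc5)c3)c3ccc(OCc5ccccc5)cc3)c2OCc5ccccc5)O[C@@H]1c1ccc(OCc5ccccc5)c(OCc5ccccc5)c1)c1cc(OCc5ccccc5)c(OCc5ccccc5)c(OCc5ccccc5)c1 | intermediate
21 | 8-bromo-undeca-O-benzyl-epiafzelechin-(4β→6)-epicatechin 3-O-gallate | O=C(O[C@@H]1Cc2c(c(Br)c(OCc5ccccc5)c([C@H]3c4c(OCc5ccccc5)cc(OCc5ccccc5)cc4O[C@H](c4ccc(OCc5ccccc5)cc4)[C@@H]3OCc5ccccc5)c2OCc5ccccc5)O[C@@H]1c1ccc(OCc5ccccc5)c(OCc5ccccc5)c1)c1cc(OCc5ccccc5)c(OCc5ccccc5)c(OCc5ccccc5)c1 | intermediate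
22 | epiafzelechin-(4β→6)-epicatechin 3-O-gallate (CNP0210310.1) | O=C(O[C@@H]1Cc2c(cc(O)c([C@H]3c4c(O)cc(O)cc4O[C@H](c4ccc(O)cc4)[C@@H]3O)c2O)O[C@@H]1c1ccc(O)c(O)c1)c1cc(O)c(O)c(O)c1 | target

**Totals and risks**

Total step count: 15.
Longest linear sequence: 8 steps (steps 5, 6, 7, 11, 12, 13, 14, 15 from 6; equally steps 8 to 15 from 12).

Steps most likely to fail:

1. Step 14 (Proposed new method). What may go wrong: insufficient facial selectivity at the planar C4 cation, proton loss or a 1,2-hydride shift from C3 before the ring closes, fragmentation of the C2–C3 bond, or intermolecular arylation. The fallback uses known chemistry, sets out from aldehyde 18 and bromide 4, and comes back at 21. It closes ring C first and forms the interflavan bond last. Aldehyde 18 is converted with trimethyl orthoformate and catalytic camphorsulfonic acid in methanol into the dimethyl acetal F1. Mild Lewis acid treatment in the presence of methanol (Sc(OTf)3, CH2Cl2/MeOH, 0 °C) then closes ring C by intramolecular Friedel–Crafts alkoxyalkylation of a ring A ortho carbon by the oxocarbenium ion, the way aryloxy acetals are closed to 4-alkoxychromans, and should give 3,5,7,4'-tetra-O-benzyl-4-methoxy-epiafzelechin F2 (C4 epimers); methanol returns any C4 cation to the ether. F2 is a classical C4 electrophile: with catalytic TMSOTf in CH2Cl2 at −78 °C and an excess of 4, whose only free ring D position is C6, the ring-A-stabilised C4 cation of the preformed 2,3-cis flavan should be attacked anti to the C3 benzyloxy group, as in established couplings of 4-alkoxy flavan-3-ols with C8-blocked nucleophiles, to give 21.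

2. Step 13. What may go wrong: slow iodine–magnesium exchange at the electron-rich, doubly ortho-substituted iodide, competing attack on the gallate ester, or base-induced epimerisation and β-elimination of the aldehyde before addition. The fallback sets out from 5 (with 18) and comes back at 21; it removes the ester so that a more reactive aryllithium can be used and introduces the gallate last. Methanolysis of 5 (K2CO3, MeOH/THF) should give 5,7,3',4'-tetra-O-benzyl-8-bromo-6-iodo-epicatechin F3. Deprotonation of its hydroxyl with MeLi and iodine–lithium exchange with n-BuLi at −78 °C should give the C6-lithio lithium alkoxide F4 (not isolated), which is added to 18 to give the gallate-free carbinol F5 (C4 epimers). Ring closure under the conditions of step 14 should give the dimer with a free lower 3-hydroxyl F6, and esterification of this single hydroxyl with commercial 3,4,5-tris(benzyloxy)benzoic acid (EDC·HCl, DMAP, CH2Cl2; Steglich-type) returns to 21.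

3. Step 11. What may go wrong: partial ionisation of the p-benzyloxybenzylic oxyphosphonium ion, with loss of stereochemical integrity at C1 and C-alkylation of the phenol, or elimination to a diene. The fallback sets out from allylboronate 8 (with 15) and comes back at 16; it carries an electron-withdrawing acyl group on the ring B oxygen through the substitution. Under the conditions of step 7, 8 and commercial 4-formylphenyl benzoate should give the pinacol borate F7 (not isolated) and, after work-up, the anti alcohol 4-[(1S,2R)-2-benzyloxy-1-hydroxybut-3-enyl]phenyl benzoate F8. Because the acyloxy group no longer stabilises a benzylic cation, the Mitsunobu reaction of F8 with 15 (n-Bu3P, TMAD, toluene) should proceed by clean inversion to the syn aryl ether benzoate F9. Methanolysis of the benzoate (K2CO3, MeOH, 0 °C) gives the phenol F10, which is benzylated at once in the same flask (BnBr, DMF), so that the phenoxide has no time to expel the ring A aryloxide, and this returns to 16.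

**Further compounds**

F1 | step 14 | dimethyl acetal of aldehyde 18 | COC(OC)[C@@H](OCc1ccccc1)[C@H](Oc1cc(OCc2ccccc2)cc(OCc2ccccc2)c1)c1ccc(OCc2ccccc2)cc1
F2 | step 14 | 3,5,7,4'-tetra-O-benzyl-4-methoxy-epiafzelechin (C4 epimers) | COC1c2c(OCc3ccccc3)cc(OCc3ccccc3)cc2O[C@H](c2ccc(OCc3ccccc3)cc2)[C@@H]1OCc1ccccc1
F3 | step 13 | 5,7,3',4'-tetra-O-benzyl-8-bromo-6-iodo-(−)-epicatechin | O[C@@H]1Cc2c(c(Br)c(OCc5ccccc5)c(I)c2OCc5ccccc5)O[C@@H]1c1ccc(OCc5ccccc5)c(OCc5ccccc5)c1
F4 | step 13 | C6-lithio lithium 3-alkoxide of F3 | [Li]O[C@@H]1Cc2c(c(Br)c(OCc5ccccc5)c([Li])c2OCc5ccccc5)O[C@@H]1c1ccc(OCc5ccccc5)c(OCc5ccccc5)c1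
F5 | step 13 | gallate-free seco-dimer carbinol (C4 epimers) | O[C@@H]1Cc2c(c(Br)c(OCc5ccccc5)c(C(O)[C@@H](OCc5ccccc5)[C@H](Oc3cc(OCc5ccccc5)cc(OCc5ccccc5)c3)c3ccc(OCc5ccccc5)cc3)c2OCc5ccccc5)O[C@@H]1c1ccc(OCc5ccccc5)c(OCc5ccccc5)c1
F6 | step 13 | 8-bromo-octa-O-benzyl-epiafzelechin-(4β→6)-epicatechin with free lower 3-hydroxyl | O[C@@H]1Cc2c(c(Br)c(OCc5ccccc5)c([C@H]3c4c(OCc5ccccc5)cc(OCc5ccccc5)cc4O[C@H](c4ccc(OCc5ccccc5)cc4)[C@@H]3OCc5ccccc5)c2OCc5ccccc5)O[C@@H]1c1ccc(OCc5ccccc5)c(OCc5ccccc5)c1
F7 | step 11 | pinacol borate ester of F8 | C=C[C@@H](OCc1ccccc1)[C@@H](OB1OC(C)(C)C(C)(C)O1)c1ccc(OC(=O)c2ccccc2)cc1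
F8 | step 11 | 4-[(1S,2R)-2-benzyloxy-1-hydroxybut-3-enyl]phenyl benzoate (anti) | C=C[C@@H](OCc1ccccc1)[C@@H](O)c1ccc(OC(=O)c2ccccc2)cc1
F9 | step 11 | 4-{(1R,2R)-2-benzyloxy-1-[3,5-bis(benzyloxy)phenoxy]but-3-enyl}phenyl benzoate (syn) | C=C[C@@H](OCc1ccccc1)[C@H](Oc1cc(OCc2ccccc2)cc(OCc2ccccc2)c1)c1ccc(OC(=O)c2ccccc2)cc1
F10 | step 11 | 4-{(1R,2R)-2-benzyloxy-1-[3,5-bis(benzyloxy)phenoxy]but-3-enyl}phenol | C=C[C@@H](OCc1ccccc1)[C@H](Oc1cc(OCc2ccccc2)cc(OCc2ccccc2)c1)c1ccc(O)cc1
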